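(Readings and results were generated by integration for substances that don't exist, noise included.)

Two questions wait for you at this bench:

1. amount of target at the end, in percent of the starting material charged for west, north-west, north-east, north, in this order
2. how that number moves from the first to the last of them (falls, then rises / hardly changes / rises, then falls / rises all the way / falls all the way)

in all of them: initiator 50 µM

| run | starting material | reagent | scavenger | remark | time |
|---|---|---|---|---|---|
| summer | 3.1 mM | 40 mM | 5 mM | run made earlier |  |
| autumn | 27 mM | 40 mM | 5 mM | run made earlier |  |
| west | 5.0 mM | 40.0 mM | 5.00 mM |  | 4.0 min |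
| north-west | 10 mM | 40.0 mM | 5.00 mM |  | 4.0 min |
| north-east | 20 mM | 40.0 mM | 5.00 mM |  | 4.0 min |
| north | 40 mM | 40.0 mM | 5.00 mM |  | 4.0 min |

| run | time / min | target / % |
|---|---|---|
| summer | 0.250 | 15.8 |
| summer | 0.333 | 19.5 |
| summer | 0.667 | 30.5 |
| summer | 1.00 | 37.1 |
| summer | 1.50 | 43.1 |
| summer | 3.00 | 50.9 |
| autumn | 0.250 | 11.8 |
| autumn | 0.333 | 13.2 |
| autumn | 0.667 | 15.6 |
| autumn | 1.00 | 18.5 |
| autumn | 1.50 | 20.6 |
| autumn | 3.00 | 22.4 |

(standard deviation of a reading: 0.5 percentage points)

- the numbers in the tables scatter by 0.5 percentage points (one standard deviation)
- "hardly changes" means that all values lie within two and a half points (for a concentration: within two and a half percent of the largest)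

From west to north, each charge of starting material is twice the one before. Reagent, scavenger and initiator stand as in the summer and autumn runs. Those runs flatten, and the larger charge ends at the smaller fraction, so take the last readings to logarithms:

log of fraction ratio / log of charge ratio = −0.356 / 0.940 = −0.379

This is the yield slope, the change in the logarithm of the end fraction per unit change in the logarithm of the charge. Each doubling of the charge multiplies the fraction by 0.769. Starting from summer, my own row for the fraction of target you will find is:

west 42.5%
north-west 32.6%
north-east 25.1%
north 19.3%

It may lean low. The readings stop at 3.00 min, and summer gained 7.8 percentage points over its last interval. Don't touch the reagent, scavenger or initiator: the slope was read with them held.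

The forecast, from a saturating curve through the two plateaus, gives 47%, 37%, 27% and 18%. That is higher than mine in west and lower in north. Its shape is falls all the way: “Yield falls throughout”.

The flasks give 45.0%, 35.1%, 26.6% and 19.1%, so the row falls all the way.

    starting material + released group ⇌ idle adduct, settled at all times (K = 23000 M⁻¹)
    starting material + second chain carrier → released group + first chain carrier (k = 1.48 × 10⁵ M⁻¹ s⁻¹)
    2 reagent → self-condensation product (k = 0.875 M⁻¹ s⁻¹)
    scavenger + released group → scavenged by-product (k = 107 M⁻¹ s⁻¹)
    2 second chain carrier → ended chains B (k = 3.00 × 10⁷ M⁻¹ s⁻¹)
    2 first chain carrier → ended chains A (k = 3.00 × 10⁷ M⁻¹ s⁻¹)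
    initiator → 2 initiating radical (k = 0.00434 s⁻¹)
    reagent + first chain carrier ⇌ target + second chain carrier (K = 0.100, k = 2.70 × 10⁵ M⁻¹ s⁻¹)
    starting material + initiating radical → capped initiator + first chain carrier (k = 6.99 × 10⁶ M⁻¹ s⁻¹)

Carried from west, the yield slope gives north-west 34.6% against 35.1% found, and north 20.5% against 19.1% found. Just after the start in west, before the chain has built up, reagent is used 370 times faster by self-condensation than by the forward step to target alone, but that ratio belongs to that moment. Counted up to 4.00 min, west has put 35.8 mM of reagent into self-condensation product and 2.25 mM into target. West holds 5.0% of its reagent at 4.00 min, and after 40.0 min it holds 0.530% of it, with target at 50.7%.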